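**Plan**

- Numbering and feature: ring A is C1 (=CH2), C2 (OH), C3 (O-angeloyl), C4 (i-Pr), C5, C9; ring B is C5, C6 (=C12H–C13H3), C7 (OAc), C8, C9. The fusion atoms C5 and C9 hold the two arms of ring B (C6 and C8–C7). At the aldehyde oxidation level C5 is the α-carbon of a C6 formyl group and C9 the β-carbon of a C9=C8–C7 enal, so the ring A bond C5–C9 is an enamine Michael bond; C1–C4 with the trans C2,C3 oxygens is the skeleton of L-tartaric acid.
- Retrosynthesis, in order: the C3 and C7 acyl groups and the C2 PMB ether; C1=CH2 (from a ketal-masked ketone) and C6=C12 (Wittig); C6–C7 of ring B (pinacol coupling of a dialdehyde); C5–C9 of ring A (amine-catalysed Michael addition); then C1–C9 (acetylide acylation), C4–isopropyl (cuprate) and C4=C5 (Wittig) of the open chain.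
- Forward: the C1–C9 chain is built linearly on diethyl L-tartrate, ring A closes first (C5–C9), ring B second (C6–C7), then the two exocyclic alkenes and the two esters follow.
- Stereochemistry: C2 and C3 from L-tartrate; C4 by anti-selective cuprate addition next to C3; C5 and C9 in the chair-like Michael closure with the matched (R)-diarylprolinol silyl ether; C7 in the chelated cis-pinacol; C6=C12 (Z) by Wittig reaction of the α-silyloxy ketone; the angelate (Z) from angelic acid.

Key step: step 12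

Remark: locants C1–C13 and the CIP descriptors of the cyclic compounds (19–31, F3–F12) follow the numbering above ("hydrindane" = bicyclo[4.3.0]nonane skeleton, "route numbering"); acyclic compounds carry the locants of their own names.

Step 1
Reactants: 1 diethyl L-tartrate [diethyl (2R,3R)-2,3-dihydroxybutanedioate]
Product: 2 diethyl (2R,3R)-2-hydroxy-3-[(4-methoxyphenyl)methoxy]butanedioate
Conditions: 4-MeOC6H4CH2Cl (1.1 equiv), Ag2O (1.5 equiv), CH2Cl2, rt, dark
Reagents that add atoms: 4-methoxybenzyl chloride, COc1ccc(CCl)cc1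
Why: Ag2O-promoted Williamson etherification is a mono-selective protection of symmetrical diols (the first ether formation deactivates the neighbouring hydroxyl), and because 1 is C2-symmetric either hydroxyl gives the same ether, so the two chain ends become different without any stereocentre being touched.

Step 2
Reactants: 2 diethyl (2R,3R)-2-hydroxy-3-[(4-methoxyphenyl)methoxy]butanedioate
Product: 3 ethyl (2R,3S)-3,4-dihydroxy-2-[(4-methoxyphenyl)methoxy]butanoate
Conditions: BH3·SMe2 (1.05 equiv), NaBH4 (5 mol %), THF, 0 °C to rt; MeOH, then aqueous work-up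
Reagents that add atoms: none
Why: Hydroxyl-directed borane reduction proceeds through an alkoxyborane at the free hydroxyl that delivers hydride only to the adjacent ester, so the ester next to the PMB ether survives and C2 and C3 are unaffected.

Step 3
Reactants: 3 ethyl (2R,3S)-3,4-dihydroxy-2-[(4-methoxyphenyl)methoxy]butanoate
Product: 5 ethyl (2R,3S)-3-[(tert-butyldimethylsilyl)oxy]-2-[(4-methoxyphenyl)methoxy]-4-[(triethylsilyl)oxy]butanoate, via primary triethylsilyl ether 4 (not isolated)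
Conditions: Et3SiCl (1.05 equiv), imidazole, CH2Cl2, −78 to −20 °C; then t-BuMe2SiOTf, 2,6-lutidine, −78 to 0 °C
Reagents that add atoms: triethylsilyl chloride, CC[Si](Cl)(CC)CC; tert-butyldimethylsilyl trifluoromethanesulfonate, CC(C)(C)[Si](C)(C)OS(=O)(=O)C(F)(F)F
Why: Silyl ether formation in two stages in one flask uses the much faster silylation of the primary hydroxyl by the silyl chloride and then the silyl triflate for the hindered secondary hydroxyl, and it caps both hydroxyls before the γ-hydroxy ester can lactonize.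

Step 4
Reactants: 5 ethyl (2R,3S)-3-[(tert-butyldimethylsilyl)oxy]-2-[(4-methoxyphenyl)methoxy]-4-[(triethylsilyl)oxy]butanoate; 6 tert-butyl (triphenylphosphoranylidene)acetate
Product: 8 1-tert-butyl 6-ethyl (2E,4S,5R)-4-[(tert-butyldimethylsilyl)oxy]-5-[(4-methoxyphenyl)methoxy]hex-2-enedioate, via aldehyde 7 (not isolated)
Conditions: (COCl)2, DMSO, CH2Cl2, −78 to −30 °C; Et3N, −78 °C; then 6, −78 °C to rt
Reagents that add atoms: none
Why: Swern oxidation applied directly to a primary triethylsilyl ether (the chlorosulfonium salt cleaves and oxidizes the labile primary Si–O unit while the secondary TBS ether is inert) followed by Wittig olefination with the ester-stabilized ylide in the same flask avoids handling the epimerizable α-silyloxy aldehyde and should give the E-enoate, as is usual for stabilized ylides in an aprotic solvent.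

Step 5
Reactants: 8 1-tert-butyl 6-ethyl (2E,4S,5R)-4-[(tert-butyldimethylsilyl)oxy]-5-[(4-methoxyphenyl)methoxy]hex-2-enedioate; 9 isopropylmagnesium chloride
Product: 11 1-tert-butyl 6-ethyl (3R,4S,5R)-4-[(tert-butyldimethylsilyl)oxy]-5-[(4-methoxyphenyl)methoxy]-3-(propan-2-yl)hexanedioate, via silyl ketene acetal 10 (not isolated)
Conditions: 9 (4 equiv), CuBr·SMe2 (2 equiv), Me3SiCl (4 equiv), THF, −78 to −40 °C; aq NH4Cl, then brief dilute HCl wash
Reagents that add atoms: none
Why: Conjugate addition of the magnesium diisopropylcuprate, accelerated by Me3SiCl, to the E-γ-silyloxy enoate should take place anti to the γ-oxygen (Felkin–Anh-type transition state with the C3–O bond antiperiplanar to the incoming copper and the C3 hydrogen eclipsing the alkene), which sets C4 with isopropyl anti to the C3 oxygen in the extended chain, that is cis on the later ring A, while both ester groups are inert to the cuprate at low temperature.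

Step 6
Reactants: 11 1-tert-butyl 6-ethyl (3R,4S,5R)-4-[(tert-butyldimethylsilyl)oxy]-5-[(4-methoxyphenyl)methoxy]-3-(propan-2-yl)hexanedioate
Product: 12 tert-butyl (3R,4S,5R)-4-[(tert-butyldimethylsilyl)oxy]-6-[methoxy(methyl)amino]-5-[(4-methoxyphenyl)methoxy]-6-oxo-3-(propan-2-yl)hexanoate
Conditions: MeNH(OMe)·HCl, i-PrMgCl (9), THF, −20 to 0 °C
Reagents that add atoms: N,O-dimethylhydroxylamine hydrochloride, CNOC.Cl
Why: Weinreb amide formation by aminolysis with the chloromagnesium amide of N,O-dimethylhydroxylamine selects the α-alkoxy ethyl ester over the bulky, unactivated tert-butyl ester and does not enolize C2.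

Step 7
Reactants: 12 tert-butyl (3R,4S,5R)-4-[(tert-butyldimethylsilyl)oxy]-6-[methoxy(methyl)amino]-5-[(4-methoxyphenyl)methoxy]-6-oxo-3-(propan-2-yl)hexanoate; 13 tert-butyldimethyl(prop-2-yn-1-yloxy)silane
Product: 14 tert-butyl (3R,4S,5R)-4,9-bis[(tert-butyldimethylsilyl)oxy]-5-[(4-methoxyphenyl)methoxy]-6-oxo-3-(propan-2-yl)non-7-ynoate
Conditions: 13, n-BuLi, THF, −78 °C; then 12, −78 to −20 °C; aq NH4Cl
Reagents that add atoms: none
Why: Acylation of the lithium acetylide by the Weinreb amide stops at the ketone stage because the chelated tetrahedral adduct persists until work-up, and the tert-butyl ester is not attacked at low temperature.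

Step 8
Reactants: 14 tert-butyl (3R,4S,5R)-4,9-bis[(tert-butyldimethylsilyl)oxy]-5-[(4-methoxyphenyl)methoxy]-6-oxo-3-(propan-2-yl)non-7-ynoate
Product: 15 tert-butyl (3R,4S,5R)-4-[(tert-butyldimethylsilyl)oxy]-5-(2-{3-[(tert-butyldimethylsilyl)oxy]prop-1-yn-1-yl}-1,3-dioxolan-2-yl)-5-[(4-methoxyphenyl)methoxy]-3-(propan-2-yl)pentanoate
Conditions: Me3SiOCH2CH2OSiMe3, Me3SiOTf (5 mol %), CH2Cl2, −78 to −20 °C; pyridine quench
Reagents that add atoms: 1,2-bis(trimethylsilyloxy)ethane, C[Si](C)(C)OCCO[Si](C)(C)C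
Why: Noyori ketalization (bis-silyl glycol ether with catalytic Me3SiOTf) is aprotic and works at low temperature, is well precedented for alkynyl ketones, whose slim alkyne leaves the carbonyl accessible, and leaves PMB ether, TBS ethers and tert-butyl ester intact; the ketal carbon is not stereogenic.

Step 9
Reactants: 15 tert-butyl (3R,4S,5R)-4-[(tert-butyldimethylsilyl)oxy]-5-(2-{3-[(tert-butyldimethylsilyl)oxy]prop-1-yn-1-yl}-1,3-dioxolan-2-yl)-5-[(4-methoxyphenyl)methoxy]-3-(propan-2-yl)pentanoate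
Product: 16 tert-butyl (3R,4S,5R)-4-[(tert-butyldimethylsilyl)oxy]-5-[2-(3-hydroxyprop-1-yn-1-yl)-1,3-dioxolan-2-yl]-5-[(4-methoxyphenyl)methoxy]-3-(propan-2-yl)pentanoate
Conditions: HF·pyridine, pyridine, THF, 0 °C
Reagents that add atoms: none
Why: Fluoride-mediated desilylation is far faster for the unhindered primary propargylic TBS ether than for the C3 TBS ether flanked by two branched carbons, and pyridine-buffered HF·pyridine does not open the dioxolane or cleave the tert-butyl ester.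

Step 10
Reactants: 16 tert-butyl (3R,4S,5R)-4-[(tert-butyldimethylsilyl)oxy]-5-[2-(3-hydroxyprop-1-yn-1-yl)-1,3-dioxolan-2-yl]-5-[(4-methoxyphenyl)methoxy]-3-(propan-2-yl)pentanoate
Product: 17 (3R,4S,5R)-4-[(tert-butyldimethylsilyl)oxy]-5-{2-[(1E)-3-hydroxyprop-1-en-1-yl]-1,3-dioxolan-2-yl}-5-[(4-methoxyphenyl)methoxy]-3-(propan-2-yl)pentan-1-ol
Conditions: NaAlH2(OCH2CH2OMe)2 (4 equiv), THF, 0 °C to rt; aq potassium sodium tartrate
Reagents that add atoms: none
Why: Alkoxide-directed trans-hydroalumination of the propargylic alcohol gives the E-allylic alcohol on protonolysis, and the same hydride reduces the tert-butyl ester to the primary alcohol; the low temperature suppresses loss of a ketal oxygen from the vinylalanate to an allene.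

Step 11
Reactants: 17 (3R,4S,5R)-4-[(tert-butyldimethylsilyl)oxy]-5-{2-[(1E)-3-hydroxyprop-1-en-1-yl]-1,3-dioxolan-2-yl}-5-[(4-methoxyphenyl)methoxy]-3-(propan-2-yl)pentan-1-ol
Product: 18 (3R,4S,5R)-4-[(tert-butyldimethylsilyl)oxy]-5-[(4-methoxyphenyl)methoxy]-5-{2-[(1E)-3-oxoprop-1-en-1-yl]-1,3-dioxolan-2-yl}-3-(propan-2-yl)pentanal (acyclic formyl enal)
Conditions: Dess–Martin periodinane (3 equiv), NaHCO3, CH2Cl2, 0 °C to rt
Reagents that add atoms: none
Why: Dess–Martin oxidation turns the primary alcohol into the aldehyde and the allylic alcohol into the E-enal in one operation under buffered conditions that neither isomerize the enal nor open the ketal, and no stereocentre is α to either new carbonyl.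

Step 12
Reactants: 18 (3R,4S,5R)-4-[(tert-butyldimethylsilyl)oxy]-5-[(4-methoxyphenyl)methoxy]-5-{2-[(1E)-3-oxoprop-1-en-1-yl]-1,3-dioxolan-2-yl}-3-(propan-2-yl)pentanal
Product: 19 (2R,3S,4S,5S,9R)-3-[(tert-butyldimethylsilyl)oxy]-5-formyl-2-[(4-methoxyphenyl)methoxy]-9-(2-oxoethyl)-4-(propan-2-yl)cyclohexan-1-one ethylene ketal (ring A dialdehyde; route numbering)
Conditions: (R)-2-[diphenyl(trimethylsilyloxy)methyl]pyrrolidine (20 mol %), PhCO2H (20 mol %), CH2Cl2 (0.05 M), 0 °C to rt
Reagents that add atoms: none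
Why: The secondary amine condenses with the saturated C6 aldehyde to an E-enamine whose nucleophilic carbon C5 adds to C9, the β-carbon of the tethered E-enal, and hydrolysis of the resulting enamine/iminium pair releases dialdehyde 19 and the catalyst; the ketal carbon C1 bears no hydrogen, so the enal cannot form a dienamine. The closest known reaction type is the secondary-amine-catalysed intramolecular Michael addition of formyl-tethered enones and enals, which gives trans-1,2-disubstituted carbocycles. Ring A closes in a 6-exo-trig mode through a chair-like transition state in which the isopropyl group and both reacting π-arms (enamine on C5, enal on C9) are equatorial, at the cost of axial oxygens on C2 and C3. C5 is controlled by the enamine face that the diphenyl(silyloxy)methyl group of the (R)-catalyst leaves open, which is the face that puts the new bond trans to the C4 isopropyl group, and C9 is controlled by the equatorial enal arm in the same chair. The step needs C4/C5 trans and C5/C9 trans; the resident C4 centre, the E geometry of enamine and enal and the matched catalyst secure this kinetically, and because C5 remains a formyl-bearing, epimerizable carbon any cis isomer can drain through the enamine into the all-equatorial product.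

Step 13
Reactants: 19 ring A dialdehyde
Product: 20 (2R,3S,4S,5S,6R,7S,9R)-3-[(tert-butyldimethylsilyl)oxy]-6,7-dihydroxy-2-[(4-methoxyphenyl)methoxy]-4-(propan-2-yl)hydrindan-1-one ethylene ketal (trans-fused; cis-6,7-diol; route numbering)
Conditions: SmI2 (2.5 equiv), t-BuOH, THF, −78 °C to rt
Reagents that add atoms: none
Why: Samarium diiodide pinacol coupling of a 1,5-dialdehyde (5-exo attack of a ketyl on the second carbonyl) should give the cis-diol because both oxygens are held on trivalent samarium in the transition state, and the pair of oxygens should take the face of ring B opposite to the C4 branch on C5, since a C6 oxygen on the other face is nearly eclipsed with C4 and its isopropyl group, which puts the C7 oxygen on the face required in the target (C6 is oxidized later, so only C7 matters).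

Step 14
Reactants: 20 pinacol diol
Product: 21 (2R,3S,4S,5S,6R,7S,9R)-3,7-bis[(tert-butyldimethylsilyl)oxy]-6-hydroxy-2-[(4-methoxyphenyl)methoxy]-4-(propan-2-yl)hydrindan-1-one ethylene ketal
Conditions: t-BuMe2SiCl (1.2 equiv), imidazole, DMF, 0 °C
Reagents that add atoms: tert-butyldimethylsilyl chloride, CC(C)(C)[Si](C)(C)Cl
Why: Silyl ether formation with the silyl chloride and imidazole discriminates the C7 hydroxyl, whose neighbour is a methylene group, from the C6 hydroxyl, which is wedged between C5 and the C4 isopropyl group.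

Step 15
Reactants: 21 C7 silyl ether
Product: 22 (2R,3S,4S,5S,7S,9R)-3,7-bis[(tert-butyldimethylsilyl)oxy]-2-[(4-methoxyphenyl)methoxy]-4-(propan-2-yl)hydrindane-1,6-dione 1-ethylene ketal
Conditions: Dess–Martin periodinane, NaHCO3, CH2Cl2, 0 °C to rt
Reagents that add atoms: none
Why: Dess–Martin oxidation of a hindered secondary alcohol is reliable and, buffered with NaHCO3, does not epimerize the α-silyloxy ketone; trans ring fusion at C5 is in any case the stable arrangement because the cis isomer would force C6 into a 1,3-diaxial contact with the C3 silyl ether.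

Step 16
Reactants: 22 C6 ketone; 23 ethyltriphenylphosphonium bromide
Product: 24 (2R,3S,4S,5S,7S,9R,6Z)-3,7-bis[(tert-butyldimethylsilyl)oxy]-6-ethylidene-2-[(4-methoxyphenyl)methoxy]-4-(propan-2-yl)hydrindan-1-one ethylene ketal
Conditions: 23, KN(SiMe3)2 (0.95 equiv per 23), THF, 0 °C; then 22, −78 °C to rt
Reagents that add atoms: none
Why: Wittig olefination with the non-stabilized, salt-free ethylidene ylide should deliver the Z-alkene (methyl on the C7 side), because α-oxygenated ketones direct the ylide substituent towards the oxygen-bearing carbon and the opposite position is blocked by C4 and its isopropyl group, and using no excess base limits enolization towards C7.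

Step 17
Reactants: 24 Z-ethylidene ketal
Product: 25 (2R,3S,4S,5S,7S,9R,6Z)-3,7-bis[(tert-butyldimethylsilyl)oxy]-6-ethylidene-2-[(4-methoxyphenyl)methoxy]-4-(propan-2-yl)hydrindan-1-one
Conditions: pyridinium p-toluenesulfonate, acetone/H2O (10:1), 60 °C
Reagents that add atoms: water, O
Why: Acid-catalysed ketal hydrolysis in wet acetone with a mild pyridinium acid removes the dioxolane, helped by relief of the 1,3-diaxial repulsion between a ketal oxygen and the C3 silyl ether, while secondary TBS ethers, the PMB ether and the trisubstituted alkene tolerate these conditions.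

Step 18
Reactants: 25 C1 ketone
Product: 26 (2S,3S,4S,5R,7S,9R,6Z)-3,7-bis[(tert-butyldimethylsilyl)oxy]-6-ethylidene-2-[(4-methoxyphenyl)methoxy]-1-methylidene-4-(propan-2-yl)hydrindane
Conditions: Cp2TiMe2 (3 equiv), toluene, 70 °C, dark
Reagents that add atoms: dimethyltitanocene, C[Ti](C)(C1C=CC=C1)C1C=CC=C1
Why: Petasis methylenation with the neutral titanium methylidene generated thermally from Cp2TiMe2 olefinates hindered, enolizable ketones without base, so that C2 (α-alkoxy) and C9 are not epimerized as they might be by a phosphorus ylide.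

Step 19
Reactants: 26 bis-silyl ether diene
Product: 27 (2S,3S,4S,5R,7S,9R,6Z)-6-ethylidene-2-[(4-methoxyphenyl)methoxy]-1-methylidene-4-(propan-2-yl)hydrindane-3,7-diol
Conditions: Bu4NF (4 equiv), THF, rt to 45 °C
Reagents that add atoms: none
Why: Fluoride-induced cleavage of both silyl ethers is uncomplicated here because the molecule carries no ester or other base-sensitive group, and gentle warming should be enough for the hindered axial C3 ether.

Step 20
Reactants: 27 C3,C7-diol
Product: 28 (2S,3S,4S,5R,7S,9R,6Z)-6-ethylidene-3-hydroxy-2-[(4-methoxyphenyl)methoxy]-1-methylidene-4-(propan-2-yl)hydrindan-7-yl acetate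
Conditions: Ac2O (1.1 equiv), pyridine, 4-(dimethylamino)pyridine (5 mol %), CH2Cl2, 0 °C
Reagents that add atoms: acetic anhydride, CC(=O)OC(C)=O
Why: Acylation with a small excess of acetic anhydride under nucleophilic catalysis should select the allylic C7 hydroxyl on the cyclopentane over the axial C3 hydroxyl, which is shielded by the adjacent isopropyl group and by the C2 PMB ether.

Step 21
Reactants: 28 C7 acetate; 29 angelic acid [(2Z)-2-methylbut-2-enoic acid]
Product: 30 (2S,3S,4S,5R,7S,9R,6Z)-7-acetoxy-6-ethylidene-2-[(4-methoxyphenyl)methoxy]-1-methylidene-4-(propan-2-yl)hydrindan-3-yl (2Z)-2-methylbut-2-enoate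
Conditions: 29, 2,4,6-trichlorobenzoyl chloride, Et3N, toluene, rt; then 28, 80 °C
Reagents that add atoms: none
Why: Esterification through the mixed 2,4,6-trichlorobenzoic anhydride of angelic acid (Yamaguchi-type activation, used without a nucleophilic catalyst) acylates hindered secondary alcohols on heating and avoids the nucleophile-induced isomerization of the Z-acyl unit to the tiglate, so the Z geometry of angelic acid is carried into the ester.

Step 22
Reactants: 30 PMB-protected diester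
Product: 31 (2S,3S,4S,5R,7S,9R,6Z)-7-acetoxy-6-ethylidene-2-hydroxy-1-methylidene-4-(propan-2-yl)hydrindan-3-yl (2Z)-2-methylbut-2-enoate (CNP0113604.1)
Conditions: DDQ (1.5 equiv), CH2Cl2/pH 7 buffer (10:1), 0 °C to rt
Reagents that add atoms: none
Why: Oxidative cleavage of the PMB ether by DDQ in buffered wet dichloromethane is selective for the electron-rich benzyl ether, leaves both esters and both alkenes untouched, and the freed axial C2 hydroxyl cannot take over the trans-diaxial C3 acyl group.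

**Compound list**

1 | diethyl L-tartrate [diethyl (2R,3R)-2,3-dihydroxybutanedioate] | CCOC(=O)[C@H](O)[C@@H](O)C(=O)OCC | starting material
2 | diethyl (2R,3R)-2-hydroxy-3-[(4-methoxyphenyl)methoxy]butanedioate | CCOC(=O)[C@H](OCc1ccc(OC)cc1)[C@@H](O)C(=O)OCC | intermediate
3 | ethyl (2R,3S)-3,4-dihydroxy-2-[(4-methoxyphenyl)methoxy]butanoate | CCOC(=O)[C@H](OCc1ccc(OC)cc1)[C@@H](O)CO | intermediate
4 | ethyl (2R,3S)-3-hydroxy-2-[(4-methoxyphenyl)methoxy]-4-[(triethylsilyl)oxy]butanoate (not isolated) | CCOC(=O)[C@H](OCc1ccc(OC)cc1)[C@@H](O)CO[Si](CC)(CC)CC | intermediate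
5 | ethyl (2R,3S)-3-[(tert-butyldimethylsilyl)oxy]-2-[(4-methoxyphenyl)methoxy]-4-[(triethylsilyl)oxy]butanoate | CCOC(=O)[C@H](OCc1ccc(OC)cc1)[C@@H](O[Si](C)(C)C(C)(C)C)CO[Si](CC)(CC)CC | intermediate
6 | tert-butyl (triphenylphosphoranylidene)acetate | CC(C)(C)OC(=O)C=P(c1ccccc1)(c1ccccc1)c1ccccc1 | starting material
7 | ethyl (2R,3R)-3-[(tert-butyldimethylsilyl)oxy]-2-[(4-methoxyphenyl)methoxy]-4-oxobutanoate (not isolated) | CCOC(=O)[C@H](OCc1ccc(OC)cc1)[C@@H](O[Si](C)(C)C(C)(C)C)C=O | intermediate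
8 | 1-tert-butyl 6-ethyl (2E,4S,5R)-4-[(tert-butyldimethylsilyl)oxy]-5-[(4-methoxyphenyl)methoxy]hex-2-enedioate | CCOC(=O)[C@H](OCc1ccc(OC)cc1)[C@@H](O[Si](C)(C)C(C)(C)C)/C=C/C(=O)OC(C)(C)C | intermediate
9 | isopropylmagnesium chloride | CC(C)[Mg]Cl | starting material
10 | ethyl (2R,3S,4S)-6-tert-butoxy-3-[(tert-butyldimethylsilyl)oxy]-2-[(4-methoxyphenyl)methoxy]-4-(propan-2-yl)-6-[(trimethylsilyl)oxy]hex-5-enoate (silyl ketene acetal; C5=C6 geometry open; not isolated) | CCOC(=O)[C@H](OCc1ccc(OC)cc1)[C@@H](O[Si](C)(C)C(C)(C)C)[C@@H](C(C)C)C=C(O[Si](C)(C)C)OC(C)(C)C | intermediate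
11 | 1-tert-butyl 6-ethyl (3R,4S,5R)-4-[(tert-butyldimethylsilyl)oxy]-5-[(4-methoxyphenyl)methoxy]-3-(propan-2-yl)hexanedioate | CCOC(=O)[C@H](OCc1ccc(OC)cc1)[C@@H](O[Si](C)(C)C(C)(C)C)[C@@H](C(C)C)CC(=O)OC(C)(C)C | intermediate
12 | tert-butyl (3R,4S,5R)-4-[(tert-butyldimethylsilyl)oxy]-6-[methoxy(methyl)amino]-5-[(4-methoxyphenyl)methoxy]-6-oxo-3-(propan-2-yl)hexanoate | CON(C)C(=O)[C@H](OCc1ccc(OC)cc1)[C@@H](O[Si](C)(C)C(C)(C)C)[C@@H](C(C)C)CC(=O)OC(C)(C)C | intermediate
13 | tert-butyldimethyl(prop-2-yn-1-yloxy)silane | C#CCO[Si](C)(C)C(C)(C)C | starting material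
14 | tert-butyl (3R,4S,5R)-4,9-bis[(tert-butyldimethylsilyl)oxy]-5-[(4-methoxyphenyl)methoxy]-6-oxo-3-(propan-2-yl)non-7-ynoate | CC(C)(C)[Si](C)(C)OCC#CC(=O)[C@H](OCc1ccc(OC)cc1)[C@@H](O[Si](C)(C)C(C)(C)C)[C@@H](C(C)C)CC(=O)OC(C)(C)C | intermediate
15 | tert-butyl (3R,4S,5R)-4-[(tert-butyldimethylsilyl)oxy]-5-(2-{3-[(tert-butyldimethylsilyl)oxy]prop-1-yn-1-yl}-1,3-dioxolan-2-yl)-5-[(4-methoxyphenyl)methoxy]-3-(propan-2-yl)pentanoate | CC(C)(C)[Si](C)(C)OCC#CC1(OCCO1)[C@H](OCc2ccc(OC)cc2)[C@@H](O[Si](C)(C)C(C)(C)C)[C@@H](C(C)C)CC(=O)OC(C)(C)C | intermediate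
16 | tert-butyl (3R,4S,5R)-4-[(tert-butyldimethylsilyl)oxy]-5-[2-(3-hydroxyprop-1-yn-1-yl)-1,3-dioxolan-2-yl]-5-[(4-methoxyphenyl)methoxy]-3-(propan-2-yl)pentanoate | OCC#CC1(OCCO1)[C@H](OCc2ccc(OC)cc2)[C@@H](O[Si](C)(C)C(C)(C)C)[C@@H](C(C)C)CC(=O)OC(C)(C)C | intermediate
17 | (3R,4S,5R)-4-[(tert-butyldimethylsilyl)oxy]-5-{2-[(1E)-3-hydroxyprop-1-en-1-yl]-1,3-dioxolan-2-yl}-5-[(4-methoxyphenyl)methoxy]-3-(propan-2-yl)pentan-1-ol | OC/C=C/C1(OCCO1)[C@H](OCc2ccc(OC)cc2)[C@@H](O[Si](C)(C)C(C)(C)C)[C@@H](C(C)C)CCO | intermediate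
18 | (3R,4S,5R)-4-[(tert-butyldimethylsilyl)oxy]-5-[(4-methoxyphenyl)methoxy]-5-{2-[(1E)-3-oxoprop-1-en-1-yl]-1,3-dioxolan-2-yl}-3-(propan-2-yl)pentanal (acyclic formyl enal) | O=CC[C@H](C(C)C)[C@H](O[Si](C)(C)C(C)(C)C)[C@@H](OCc1ccc(OC)cc1)C2(OCCO2)/C=C/C=O | intermediate
19 | (2R,3S,4S,5S,9R)-3-[(tert-butyldimethylsilyl)oxy]-5-formyl-2-[(4-methoxyphenyl)methoxy]-9-(2-oxoethyl)-4-(propan-2-yl)cyclohexan-1-one ethylene ketal (ring A dialdehyde; route numbering) | O=CC[C@H]1C2(OCCO2)[C@H](OCc3ccc(OC)cc3)[C@@H](O[Si](C)(C)C(C)(C)C)[C@@H](C(C)C)[C@@H]1C=O | intermediate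
20 | (2R,3S,4S,5S,6R,7S,9R)-3-[(tert-butyldimethylsilyl)oxy]-6,7-dihydroxy-2-[(4-methoxyphenyl)methoxy]-4-(propan-2-yl)hydrindan-1-one ethylene ketal (trans-fused; route numbering) | O1CCOC12[C@H](OCc4ccc(OC)cc4)[C@@H](O[Si](C)(C)C(C)(C)C)[C@@H](C(C)C)[C@@H]3[C@@H](O)[C@@H](O)C[C@@H]23 | intermediate
21 | (2R,3S,4S,5S,6R,7S,9R)-3,7-bis[(tert-butyldimethylsilyl)oxy]-6-hydroxy-2-[(4-methoxyphenyl)methoxy]-4-(propan-2-yl)hydrindan-1-one ethylene ketal | O1CCOC12[C@H](OCc4ccc(OC)cc4)[C@@H](O[Si](C)(C)C(C)(C)C)[C@@H](C(C)C)[C@@H]3[C@@H](O)[C@@H](O[Si](C)(C)C(C)(C)C)C[C@@H]23 | intermediate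
22 | (2R,3S,4S,5S,7S,9R)-3,7-bis[(tert-butyldimethylsilyl)oxy]-2-[(4-methoxyphenyl)methoxy]-4-(propan-2-yl)hydrindane-1,6-dione 1-ethylene ketal | O1CCOC12[C@H](OCc4ccc(OC)cc4)[C@@H](O[Si](C)(C)C(C)(C)C)[C@@H](C(C)C)[C@@H]3C(=O)[C@@H](O[Si](C)(C)C(C)(C)C)C[C@@H]23 | intermediate
23 | ethyltriphenylphosphonium bromide | CC[P+](c1ccccc1)(c1ccccc1)c1ccccc1.[Br-] | starting material
24 | (2R,3S,4S,5S,7S,9R,6Z)-3,7-bis[(tert-butyldimethylsilyl)oxy]-6-ethylidene-2-[(4-methoxyphenyl)methoxy]-4-(propan-2-yl)hydrindan-1-one ethylene ketal | O1CCOC12[C@H](OCc4ccc(OC)cc4)[C@@H](O[Si](C)(C)C(C)(C)C)[C@@H](C(C)C)[C@@H]3/C(=C/C)[C@@H](O[Si](C)(C)C(C)(C)C)C[C@@H]23 | intermediate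
25 | (2R,3S,4S,5S,7S,9R,6Z)-3,7-bis[(tert-butyldimethylsilyl)oxy]-6-ethylidene-2-[(4-methoxyphenyl)methoxy]-4-(propan-2-yl)hydrindan-1-one | O=C1[C@H](OCc3ccc(OC)cc3)[C@@H](O[Si](C)(C)C(C)(C)C)[C@@H](C(C)C)[C@@H]2/C(=C/C)[C@@H](O[Si](C)(C)C(C)(C)C)C[C@@H]12 | intermediate
26 | (2S,3S,4S,5R,7S,9R,6Z)-3,7-bis[(tert-butyldimethylsilyl)oxy]-6-ethylidene-2-[(4-methoxyphenyl)methoxy]-1-methylidene-4-(propan-2-yl)hydrindane | C=C1[C@H](OCc3ccc(OC)cc3)[C@@H](O[Si](C)(C)C(C)(C)C)[C@@H](C(C)C)[C@@H]2/C(=C/C)[C@@H](O[Si](C)(C)C(C)(C)C)C[C@@H]12 | intermediate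
27 | (2S,3S,4S,5R,7S,9R,6Z)-6-ethylidene-2-[(4-methoxyphenyl)methoxy]-1-methylidene-4-(propan-2-yl)hydrindane-3,7-diol | C=C1[C@H](OCc3ccc(OC)cc3)[C@@H](O)[C@@H](C(C)C)[C@@H]2/C(=C/C)[C@@H](O)C[C@@H]12 | intermediate
28 | (2S,3S,4S,5R,7S,9R,6Z)-6-ethylidene-3-hydroxy-2-[(4-methoxyphenyl)methoxy]-1-methylidene-4-(propan-2-yl)hydrindan-7-yl acetate | C=C1[C@H](OCc3ccc(OC)cc3)[C@@H](O)[C@@H](C(C)C)[C@@H]2/C(=C/C)[C@@H](OC(C)=O)C[C@@H]12 | intermediate
29 | angelic acid [(2Z)-2-methylbut-2-enoic acid] | C/C=C(/C)C(=O)O | starting material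
30 | (2S,3S,4S,5R,7S,9R,6Z)-7-acetoxy-6-ethylidene-2-[(4-methoxyphenyl)methoxy]-1-methylidene-4-(propan-2-yl)hydrindan-3-yl (2Z)-2-methylbut-2-enoate | C=C1[C@H](OCc3ccc(OC)cc3)[C@@H](OC(=O)/C(C)=C\C)[C@@H](C(C)C)[C@@H]2/C(=C/C)[C@@H](OC(C)=O)C[C@@H]12 | intermediate
31 | (2S,3S,4S,5R,7S,9R,6Z)-7-acetoxy-6-ethylidene-2-hydroxy-1-methylidene-4-(propan-2-yl)hydrindan-3-yl (2Z)-2-methylbut-2-enoate (CNP0113604.1) | C=C1[C@H](O)[C@@H](OC(=O)/C(C)=C\C)[C@@H](C(C)C)[C@@H]2/C(=C/C)[C@@H](OC(C)=O)C[C@@H]12 | target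

**Totals and risks**

Total step count: 22. Longest linear sequence: 22 steps from diethyl L-tartrate (1); the route is fully linear, and 6, 9, 13, 23 and 29 are purchased.

Steps most likely to fail:

1. Step 12 (key Michael closure). The enamine may fail to engage the enal β-carbon next to the fully substituted ketal carbon, so that conversion stalls or intermolecular aldol condensation takes over, or the closure may pass through the other enamine face. Fallback (ester-enolate Michael cyclization, same C5–C9 bond): setting out from 18, both formyl groups are oxidized under Pinnick conditions (NaClO2, NaH2PO4, 2-methylbut-2-ene, t-BuOH/H2O) to the diacid F1, which is esterified with Me3SiCHN2 to the dimethyl diester F2. NaOMe in MeOH then closes ring A by Michael addition of the saturated ester enolate to the enoate under thermodynamic control, which should give the cyclized diester F3 with the C4, C5 and C9 substituents equatorial. LiAlH4 reduces this to the diol F4, and Swern oxidation brings the route back to 19.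

2. Step 16 (ethylidenation). The basic ylide may deprotonate the hindered α-silyloxy ketone (enolization, epimerization at C7, silyl migration) instead of adding to it, or the Z/E discrimination may be insufficient. Fallback (Peterson olefination with stereospecific elimination): setting out from 22, addition of 1-(trimethylsilyl)ethylmagnesium chloride in the presence of anhydrous CeCl3 (a weakly basic organocerium reagent) gives the β-hydroxysilane F5 as two separable diastereomers. Each is eliminated stereospecifically, one by syn elimination with KH in THF and the other by anti elimination with BF3·OEt2 at −78 °C, the mode being chosen so that both converge on the Z-alkene and the route is rejoined at 24.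

3. Step 13 (pinacol closure of ring B). Poor facial selectivity: the coupling may close on the face of ring B that carries the C4 branch, which leaves C7 with the wrong configuration. Fallback (C7 set by inversion instead of by the ring closure): setting out from 19, the 6,7-bis-epimeric cis-diol F6 is carried through the operations of steps 14 to 19 unchanged. This gives in turn the C7 silyl ether F7, the ketone F8, the Z-ethylidene compound F9, the C1 ketone F10, the methylidene compound F11 and the diol F12. The acetate is then introduced with inversion at the allylic C7 hydroxyl by a Mitsunobu reaction (AcOH, PPh3, diisopropyl azodicarboxylate, THF, 0 °C), which takes the place of step 20 and joins the route at 28.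

**Further compounds**

F1 | step 12 | (3R,4S,5R)-4-[(tert-butyldimethylsilyl)oxy]-5-{2-[(E)-2-carboxyethenyl]-1,3-dioxolan-2-yl}-5-[(4-methoxyphenyl)methoxy]-3-(propan-2-yl)pentanoic acid (diacid) | OC(=O)C[C@H](C(C)C)[C@H](O[Si](C)(C)C(C)(C)C)[C@@H](OCc1ccc(OC)cc1)C2(OCCO2)/C=C/C(=O)O
F2 | step 12 | methyl (3R,4S,5R)-4-[(tert-butyldimethylsilyl)oxy]-5-{2-[(1E)-3-methoxy-3-oxoprop-1-en-1-yl]-1,3-dioxolan-2-yl}-5-[(4-methoxyphenyl)methoxy]-3-(propan-2-yl)pentanoate (dimethyl diester) | COC(=O)C[C@H](C(C)C)[C@H](O[Si](C)(C)C(C)(C)C)[C@@H](OCc1ccc(OC)cc1)C2(OCCO2)/C=C/C(=O)OC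
F3 | step 12 | methyl (2R,3S,4S,5S,9R)-3-[(tert-butyldimethylsilyl)oxy]-9-(2-methoxy-2-oxoethyl)-2-[(4-methoxyphenyl)methoxy]-1-oxo-4-(propan-2-yl)cyclohexane-5-carboxylate 1-ethylene ketal (cyclized diester; route numbering) | COC(=O)C[C@H]1C2(OCCO2)[C@H](OCc3ccc(OC)cc3)[C@@H](O[Si](C)(C)C(C)(C)C)[C@@H](C(C)C)[C@@H]1C(=O)OC
F4 | step 12 | (2R,3S,4S,5S,9R)-3-[(tert-butyldimethylsilyl)oxy]-9-(2-hydroxyethyl)-5-(hydroxymethyl)-2-[(4-methoxyphenyl)methoxy]-4-(propan-2-yl)cyclohexan-1-one ethylene ketal (diol; route numbering) | OCC[C@H]1C2(OCCO2)[C@H](OCc3ccc(OC)cc3)[C@@H](O[Si](C)(C)C(C)(C)C)[C@@H](C(C)C)[C@@H]1CO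
F5 | step 16 | (2R,3S,4S,5S,7S,9R)-3,7-bis[(tert-butyldimethylsilyl)oxy]-6-hydroxy-2-[(4-methoxyphenyl)methoxy]-4-(propan-2-yl)-6-[1-(trimethylsilyl)ethyl]hydrindan-1-one ethylene ketal (β-hydroxysilane; both diastereomers at C6 and C12 are used) | O1CCOC12[C@H](OCc4ccc(OC)cc4)[C@@H](O[Si](C)(C)C(C)(C)C)[C@@H](C(C)C)[C@@H]3C(O)(C(C)[Si](C)(C)C)[C@@H](O[Si](C)(C)C(C)(C)C)C[C@@H]23
F6 | step 13 | (2R,3S,4S,5S,6S,7R,9R)-3-[(tert-butyldimethylsilyl)oxy]-6,7-dihydroxy-2-[(4-methoxyphenyl)methoxy]-4-(propan-2-yl)hydrindan-1-one ethylene ketal (6,7-bis-epimeric cis-diol) | O1CCOC12[C@H](OCc4ccc(OC)cc4)[C@@H](O[Si](C)(C)C(C)(C)C)[C@@H](C(C)C)[C@@H]3[C@H](O)[C@H](O)C[C@@H]23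
F7 | step 13 | (2R,3S,4S,5S,6S,7R,9R)-3,7-bis[(tert-butyldimethylsilyl)oxy]-6-hydroxy-2-[(4-methoxyphenyl)methoxy]-4-(propan-2-yl)hydrindan-1-one ethylene ketal (C7 silyl ether) | O1CCOC12[C@H](OCc4ccc(OC)cc4)[C@@H](O[Si](C)(C)C(C)(C)C)[C@@H](C(C)C)[C@@H]3[C@H](O)[C@H](O[Si](C)(C)C(C)(C)C)C[C@@H]23
F8 | step 13 | (2R,3S,4S,5S,7R,9R)-3,7-bis[(tert-butyldimethylsilyl)oxy]-2-[(4-methoxyphenyl)methoxy]-4-(propan-2-yl)hydrindane-1,6-dione 1-ethylene ketal (ketone) | O1CCOC12[C@H](OCc4ccc(OC)cc4)[C@@H](O[Si](C)(C)C(C)(C)C)[C@@H](C(C)C)[C@@H]3C(=O)[C@H](O[Si](C)(C)C(C)(C)C)C[C@@H]23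
F9 | step 13 | (2R,3S,4S,5S,7R,9R,6Z)-3,7-bis[(tert-butyldimethylsilyl)oxy]-6-ethylidene-2-[(4-methoxyphenyl)methoxy]-4-(propan-2-yl)hydrindan-1-one ethylene ketal (Z-ethylidene compound) | O1CCOC12[C@H](OCc4ccc(OC)cc4)[C@@H](O[Si](C)(C)C(C)(C)C)[C@@H](C(C)C)[C@@H]3/C(=C/C)[C@H](O[Si](C)(C)C(C)(C)C)C[C@@H]23
F10 | step 13 | (2R,3S,4S,5S,7R,9R,6Z)-3,7-bis[(tert-butyldimethylsilyl)oxy]-6-ethylidene-2-[(4-methoxyphenyl)methoxy]-4-(propan-2-yl)hydrindan-1-one (C1 ketone) | O=C1[C@H](OCc3ccc(OC)cc3)[C@@H](O[Si](C)(C)C(C)(C)C)[C@@H](C(C)C)[C@@H]2/C(=C/C)[C@H](O[Si](C)(C)C(C)(C)C)C[C@@H]12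
F11 | step 13 | (2S,3S,4S,5R,7R,9R,6Z)-3,7-bis[(tert-butyldimethylsilyl)oxy]-6-ethylidene-2-[(4-methoxyphenyl)methoxy]-1-methylidene-4-(propan-2-yl)hydrindane (methylidene compound) | C=C1[C@H](OCc3ccc(OC)cc3)[C@@H](O[Si](C)(C)C(C)(C)C)[C@@H](C(C)C)[C@@H]2/C(=C/C)[C@H](O[Si](C)(C)C(C)(C)C)C[C@@H]12
F12 | step 13 | (2S,3S,4S,5R,7R,9R,6Z)-6-ethylidene-2-[(4-methoxyphenyl)methoxy]-1-methylidene-4-(propan-2-yl)hydrindane-3,7-diol (diol) | C=C1[C@H](OCc3ccc(OC)cc3)[C@@H](O)[C@@H](C(C)C)[C@@H]2/C(=C/C)[C@H](O)C[C@@H]12
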